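**Retrosynthetic overview**
1. The target is unmasked last by hydrogenolysis of the tribenzyl-protected tridepside 27 (one benzyl ester on ring A, two benzyl ethers on ring C).
2. The two aryl ester bonds are cut: 27 ⇐ didepside acid 25 + ring-A phenol 13; 25 ⇐ ring-C acid 8 + ring-B phenol 22 (mixed-anhydride esterifications, B–C bond first).
3. All three benzoate units come from one resorcylate, methyl 2,4-dihydroxy-3,6-dimethylbenzoate 6; ring B gets its extra C5 methyl by formylation and reduction.
4. 6 ⇐ aromatisation of cyclohexane-1,3-dione 4 ⇐ intermolecular Michael addition of dimethyl malonate 1 to (E)-hex-4-en-3-one 2 followed by Claisen ring closure (key C–C bond formation).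
5. Ring order: the benzenoid carbocycle is the only ring built; it is made once and elaborated three times (ring C, ring A, ring B).

**Assumptions**
- The target has no stereocentre and no stereogenic double bond; it is achiral, so no enantiocontrol is needed.
- Salts of a numbered compound formed in the flask (enolates, phenoxides, carboxylates) are treated as that compound and not numbered separately.

**Route**

Step 1
Reactants: 1 dimethyl malonate; 2 (E)-hex-4-en-3-one
Product: 4 methyl 3,6-dimethyl-2,4-dioxocyclohexane-1-carboxylate (diastereomer/enol mixture), via Michael adduct 3 (not isolated)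
Conditions: NaOMe (1.1 equiv), MeOH, 0 °C → reflux, 4 h; then aq. HCl to pH 2
Reagents that add atoms: none
Why: Michael addition of the malonate anion to the enone, then Claisen (Dieckmann-type) attack of the ethyl-ketone enolate on a malonate ester, closes the six-membered ring and is driven by deprotonation of the β-dicarbonyl product; the stereocentres are racemic and vanish on aromatisation.

Step 2
Reactants: 4 methyl 3,6-dimethyl-2,4-dioxocyclohexane-1-carboxylate
Product: 6 methyl 2,4-dihydroxy-3,6-dimethylbenzoate, via 3-chloro-dione 5 (not isolated)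
Conditions: NCS (1.05 equiv), DMF, 0 °C → rt, 1 h; then 90 °C, 2 h
Reagents that add atoms: none
Why: Electrophilic chlorination at the doubly activated C3, followed by enolisation and vinylogous dehydrochlorination, gives the aromatic resorcylate (halogenation–dehydrohalogenation aromatisation).

Step 3
Reactants: 6 methyl 2,4-dihydroxy-3,6-dimethylbenzoate
Product: 7 methyl 2,4-bis(benzyloxy)-3,6-dimethylbenzoate
Conditions: BnBr (2.5 equiv), K2CO3 (3 equiv), DMF, 70 °C, 12 h
Reagents that add atoms: benzyl bromide, BrCc1ccccc1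
Why: Williamson etherification with excess reagent in hot DMF alkylates both the free 4-OH and the chelated 2-OH.

Step 4
Reactants: 7 methyl 2,4-bis(benzyloxy)-3,6-dimethylbenzoate
Product: 8 2,4-bis(benzyloxy)-3,6-dimethylbenzoic acid
Conditions: KOH (5 equiv), DMSO/H2O 4:1, 100 °C, 6 h; then 2 M HCl, 0 °C
Reagents that add atoms: potassium hydroxide, [K+].[OH-]
Why: Saponification of the hindered 2,6-disubstituted ester needs poorly solvated hydroxide in aqueous DMSO; benzyl ethers are inert to base.

Step 5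
Reactants: 6 methyl 2,4-dihydroxy-3,6-dimethylbenzoate
Product: 9 methyl 4-(benzyloxy)-2-hydroxy-3,6-dimethylbenzoate
Conditions: BnBr (1.05 equiv), K2CO3 (1.2 equiv), acetone, reflux, 6 h
Reagents that add atoms: benzyl bromide, BrCc1ccccc1
Why: Regioselective Williamson etherification: the 2-OH is hydrogen-bonded to the ester carbonyl and reacts much more slowly than the 4-OH.

Step 6
Reactants: 9 methyl 4-(benzyloxy)-2-hydroxy-3,6-dimethylbenzoate
Product: 10 methyl 4-(benzyloxy)-2-methoxy-3,6-dimethylbenzoate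
Conditions: MeI (3 equiv), K2CO3 (3 equiv), DMF, 50 °C, 12 h
Reagents that add atoms: iodomethane, CI
Why: Williamson O-methylation of the remaining chelated phenol under forcing conditions with a small electrophile.

Step 7
Reactants: 10 methyl 4-(benzyloxy)-2-methoxy-3,6-dimethylbenzoate
Product: 11 4-(benzyloxy)-2-methoxy-3,6-dimethylbenzoic acid
Conditions: KOH (5 equiv), DMSO/H2O 4:1, 100 °C; then 2 M HCl, 0 °C
Reagents that add atoms: potassium hydroxide, [K+].[OH-]
Why: Saponification of the hindered ester as in step 4; both ethers are base-stable.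

Step 8
Reactants: 11 4-(benzyloxy)-2-methoxy-3,6-dimethylbenzoic acid
Product: 12 4-hydroxy-2-methoxy-3,6-dimethylbenzoic acid
Conditions: H2 (1 atm), 10% Pd/C, EtOAc, rt
Reagents that add atoms: none
Why: Catalytic hydrogenolysis cleaves the benzylic C–O bond under neutral conditions, so the electron-rich acid does not decarboxylate.

Step 9
Reactants: 12 4-hydroxy-2-methoxy-3,6-dimethylbenzoic acid
Product: 13 benzyl 4-hydroxy-2-methoxy-3,6-dimethylbenzoate
Conditions: BnBr (1.05 equiv), KHCO3 (1.2 equiv), DMF, rt → 40 °C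
Reagents that add atoms: benzyl bromide, BrCc1ccccc1
Why: Chemoselective carboxylate O-alkylation (SN2): bicarbonate deprotonates the acid but not the phenol, and the reaction at the benzyl carbon is not slowed by the crowded carbonyl.

Step 10
Reactants: 6 methyl 2,4-dihydroxy-3,6-dimethylbenzoate
Product: 15 methyl 3-formyl-4,6-dihydroxy-2,5-dimethylbenzoate, via α-chloro ether 14 (not isolated)
Conditions: Cl2CHOMe (1.5 equiv), TiCl4 (3 equiv), CH2Cl2, 0 °C, 2 h; then ice/1 M HCl
Reagents that add atoms: dichloromethyl methyl ether, COC(Cl)Cl; water, O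
Why: Rieche formylation: the titanium phenoxide directs the electrophile to the only free ring position (ortho to 4-OH, para to 2-OH), and aqueous work-up hydrolyses the chloro ether to the aldehyde.

Step 11
Reactants: 15 methyl 3-formyl-4,6-dihydroxy-2,5-dimethylbenzoate
Product: 17 methyl 2,4-dihydroxy-3,5,6-trimethylbenzoate, via benzylic alcohol 16 (not isolated)
Conditions: Et3SiH (3 equiv), TFA, 0 °C → rt
Reagents that add atoms: none
Why: Ionic hydrogenation: the ortho/para-hydroxy groups stabilise the benzylic cation (quinone methide), so hydride transfer from silane takes the aldehyde through the alcohol to the methyl group without touching the ester.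

Step 12
Reactants: 17 methyl 2,4-dihydroxy-3,5,6-trimethylbenzoate
Product: 18 methyl 4-(benzyloxy)-2-hydroxy-3,5,6-trimethylbenzoate
Conditions: BnBr (1.1 equiv), K2CO3 (1.3 equiv), DMF, rt → 40 °C
Reagents that add atoms: benzyl bromide, BrCc1ccccc1
Why: Regioselective Williamson etherification of the non-chelated 4-OH, as in step 5; the unhindered benzyl electrophile tolerates the two flanking methyls.

Step 13
Reactants: 18 methyl 4-(benzyloxy)-2-hydroxy-3,5,6-trimethylbenzoate
Product: 19 methyl 4-(benzyloxy)-2-methoxy-3,5,6-trimethylbenzoate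
Conditions: MeI (3 equiv), K2CO3 (3 equiv), DMF, 50 °C, 12 h
Reagents that add atoms: iodomethane, CI
Why: Williamson O-methylation of the chelated 2-OH, as in step 6.

Step 14
Reactants: 19 methyl 4-(benzyloxy)-2-methoxy-3,5,6-trimethylbenzoate
Product: 20 4-(benzyloxy)-2-methoxy-3,5,6-trimethylbenzoic acid
Conditions: KOH (6 equiv), DMSO/H2O 4:1, 110 °C; then 2 M HCl, 0 °C
Reagents that add atoms: potassium hydroxide, [K+].[OH-]
Why: Saponification of the hindered ester with hydroxide in aqueous DMSO, as in steps 4 and 7.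

Step 15
Reactants: 20 4-(benzyloxy)-2-methoxy-3,5,6-trimethylbenzoic acid
Product: 21 4-hydroxy-2-methoxy-3,5,6-trimethylbenzoic acid
Conditions: H2 (1 atm), 10% Pd/C, EtOAc, rt
Reagents that add atoms: none
Why: Neutral catalytic hydrogenolysis of the benzyl ether, as in step 8.

Step 16
Reactants: 21 4-hydroxy-2-methoxy-3,5,6-trimethylbenzoic acid
Product: 22 prop-2-en-1-yl 4-hydroxy-2-methoxy-3,5,6-trimethylbenzoate
Conditions: allyl bromide (1.1 equiv), KHCO3 (1.2 equiv), DMF, rt
Reagents that add atoms: allyl bromide, C=CCBr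
Why: Chemoselective carboxylate O-alkylation (SN2); the phenol is not deprotonated by bicarbonate and is shielded by two ortho methyls.

Step 17
Reactants: 8 2,4-bis(benzyloxy)-3,6-dimethylbenzoic acid; 22 prop-2-en-1-yl 4-hydroxy-2-methoxy-3,5,6-trimethylbenzoate
Product: 24 prop-2-en-1-yl 4-{[2,4-bis(benzyloxy)-3,6-dimethylbenzoyl]oxy}-2-methoxy-3,5,6-trimethylbenzoate, via mixed anhydride 23 (not isolated)
Conditions: 8, TFAA (4 equiv), toluene, 0 °C → rt, 30 min; then 22, rt, 12 h
Reagents that add atoms: none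
Why: TFAA mixed-anhydride esterification: the electron-rich 2,6-disubstituted acid gives an acyl trifluoroacetate (acylium-like, sterically small) that acylates even the di-ortho-methyl phenol; allyl ester and benzyl ethers tolerate the TFA formed.

Step 18
Reactants: 24 prop-2-en-1-yl 4-{[2,4-bis(benzyloxy)-3,6-dimethylbenzoyl]oxy}-2-methoxy-3,5,6-trimethylbenzoate
Product: 25 4-{[2,4-bis(benzyloxy)-3,6-dimethylbenzoyl]oxy}-2-methoxy-3,5,6-trimethylbenzoic acid
Conditions: Pd(PPh3)4 (5 mol%), morpholine (5 equiv), THF, rt; then 1 M HCl wash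
Reagents that add atoms: none
Why: Tsuji–Trost deallylation: Pd(0) ionises the allyl ester and morpholine traps the π-allyl; the hindered aryl ester and the benzyl ethers are untouched.

Step 19
Reactants: 25 4-{[2,4-bis(benzyloxy)-3,6-dimethylbenzoyl]oxy}-2-methoxy-3,5,6-trimethylbenzoic acid; 13 benzyl 4-hydroxy-2-methoxy-3,6-dimethylbenzoate
Product: 27 benzyl 4-[(4-{[2,4-bis(benzyloxy)-3,6-dimethylbenzoyl]oxy}-2-methoxy-3,5,6-trimethylbenzoyl)oxy]-2-methoxy-3,6-dimethylbenzoate, via mixed anhydride 26 (not isolated)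
Conditions: 25, TFAA (4 equiv), toluene, 0 °C → rt, 30 min; then 13, rt, 12 h
Reagents that add atoms: none
Why: Second TFAA mixed-anhydride esterification; the ortho-methoxy group stabilises the acylium-like species, the phenol of 13 has only one ortho substituent, and the existing depside ester and benzyl ester survive the acid.

Step 20
Reactants: 27 benzyl 4-[(4-{[2,4-bis(benzyloxy)-3,6-dimethylbenzoyl]oxy}-2-methoxy-3,5,6-trimethylbenzoyl)oxy]-2-methoxy-3,6-dimethylbenzoate
Product: 28 4-({4-[(2,4-dihydroxy-3,6-dimethylbenzoyl)oxy]-2-methoxy-3,5,6-trimethylbenzoyl}oxy)-2-methoxy-3,6-dimethylbenzoic acid (target)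
Conditions: H2 (1 atm), 10% Pd/C, EtOAc, rt
Reagents that add atoms: none
Why: Global catalytic hydrogenolysis removes the benzyl ester and both benzyl ethers under neutral conditions that leave the two aryl ester links and the methyl ethers intact; no stereocentre is present.

**Compound list**
1 | dimethyl malonate | COC(=O)CC(=O)OC | starting material
2 | (E)-hex-4-en-3-one | CCC(=O)/C=C/C | starting material
3 | dimethyl 2-(4-oxohexan-2-yl)propanedioate (racemic Michael adduct, not isolated) | CCC(=O)CC(C)C(C(=O)OC)C(=O)OC | intermediate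
4 | methyl 3,6-dimethyl-2,4-dioxocyclohexane-1-carboxylate (diastereomer/enol mixture) | COC(=O)C1C(C)CC(=O)C(C)C1=O | intermediate
5 | methyl 3-chloro-3,6-dimethyl-2,4-dioxocyclohexane-1-carboxylate (not isolated) | COC(=O)C1C(C)CC(=O)C(C)(Cl)C1=O | intermediate
6 | methyl 2,4-dihydroxy-3,6-dimethylbenzoate | COC(=O)c1c(C)cc(O)c(C)c1O | intermediate
7 | methyl 2,4-bis(benzyloxy)-3,6-dimethylbenzoate | COC(=O)c1c(C)cc(OCc2ccccc2)c(C)c1OCc1ccccc1 | intermediate
8 | 2,4-bis(benzyloxy)-3,6-dimethylbenzoic acid | OC(=O)c1c(C)cc(OCc2ccccc2)c(C)c1OCc1ccccc1 | intermediate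
9 | methyl 4-(benzyloxy)-2-hydroxy-3,6-dimethylbenzoate | COC(=O)c1c(C)cc(OCc2ccccc2)c(C)c1O | intermediate
10 | methyl 4-(benzyloxy)-2-methoxy-3,6-dimethylbenzoate | COC(=O)c1c(C)cc(OCc2ccccc2)c(C)c1OC | intermediate
11 | 4-(benzyloxy)-2-methoxy-3,6-dimethylbenzoic acid | COc1c(C)c(OCc2ccccc2)cc(C)c1C(=O)O | intermediate
12 | 4-hydroxy-2-methoxy-3,6-dimethylbenzoic acid | COc1c(C)c(O)cc(C)c1C(=O)O | intermediate
13 | benzyl 4-hydroxy-2-methoxy-3,6-dimethylbenzoate | COc1c(C)c(O)cc(C)c1C(=O)OCc1ccccc1 | intermediate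
14 | methyl 3-[chloro(methoxy)methyl]-4,6-dihydroxy-2,5-dimethylbenzoate (racemic, as Ti complex, not isolated) | COC(=O)c1c(C)c(C(Cl)OC)c(O)c(C)c1O | intermediate
15 | methyl 3-formyl-4,6-dihydroxy-2,5-dimethylbenzoate | COC(=O)c1c(C)c(C=O)c(O)c(C)c1O | intermediate
16 | methyl 4,6-dihydroxy-3-(hydroxymethyl)-2,5-dimethylbenzoate (not isolated) | COC(=O)c1c(C)c(CO)c(O)c(C)c1O | intermediate
17 | methyl 2,4-dihydroxy-3,5,6-trimethylbenzoate | COC(=O)c1c(C)c(C)c(O)c(C)c1O | intermediate
18 | methyl 4-(benzyloxy)-2-hydroxy-3,5,6-trimethylbenzoate | COC(=O)c1c(C)c(C)c(OCc2ccccc2)c(C)c1O | intermediate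
19 | methyl 4-(benzyloxy)-2-methoxy-3,5,6-trimethylbenzoate | COC(=O)c1c(C)c(C)c(OCc2ccccc2)c(C)c1OC | intermediate
20 | 4-(benzyloxy)-2-methoxy-3,5,6-trimethylbenzoic acid | COc1c(C)c(OCc2ccccc2)c(C)c(C)c1C(=O)O | intermediate
21 | 4-hydroxy-2-methoxy-3,5,6-trimethylbenzoic acid | COc1c(C)c(O)c(C)c(C)c1C(=O)O | intermediate
22 | prop-2-en-1-yl 4-hydroxy-2-methoxy-3,5,6-trimethylbenzoate | COc1c(C)c(O)c(C)c(C)c1C(=O)OCC=C | intermediate
23 | 2,4-bis(benzyloxy)-3,6-dimethylbenzoic trifluoroacetic anhydride (not isolated) | O=C(OC(=O)C(F)(F)F)c1c(C)cc(OCc2ccccc2)c(C)c1OCc1ccccc1 | intermediate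
24 | prop-2-en-1-yl 4-{[2,4-bis(benzyloxy)-3,6-dimethylbenzoyl]oxy}-2-methoxy-3,5,6-trimethylbenzoate | COc1c(C)c(OC(=O)c2c(C)cc(OCc3ccccc3)c(C)c2OCc2ccccc2)c(C)c(C)c1C(=O)OCC=C | intermediate
25 | 4-{[2,4-bis(benzyloxy)-3,6-dimethylbenzoyl]oxy}-2-methoxy-3,5,6-trimethylbenzoic acid | COc1c(C)c(OC(=O)c2c(C)cc(OCc3ccccc3)c(C)c2OCc2ccccc2)c(C)c(C)c1C(=O)O | intermediate
26 | 4-{[2,4-bis(benzyloxy)-3,6-dimethylbenzoyl]oxy}-2-methoxy-3,5,6-trimethylbenzoic trifluoroacetic anhydride (not isolated) | COc1c(C)c(OC(=O)c2c(C)cc(OCc3ccccc3)c(C)c2OCc2ccccc2)c(C)c(C)c1C(=O)OC(=O)C(F)(F)F | intermediate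
27 | benzyl 4-[(4-{[2,4-bis(benzyloxy)-3,6-dimethylbenzoyl]oxy}-2-methoxy-3,5,6-trimethylbenzoyl)oxy]-2-methoxy-3,6-dimethylbenzoate | COc1c(C)c(OC(=O)c2c(C)c(C)c(OC(=O)c3c(C)cc(OCc4ccccc4)c(C)c3OCc3ccccc3)c(C)c2OC)cc(C)c1C(=O)OCc1ccccc1 | intermediate
28 | 4-({4-[(2,4-dihydroxy-3,6-dimethylbenzoyl)oxy]-2-methoxy-3,5,6-trimethylbenzoyl}oxy)-2-methoxy-3,6-dimethylbenzoic acid (CNP0425440.0, achiral) | COc1c(C)c(OC(=O)c2c(C)c(C)c(OC(=O)c3c(C)cc(O)c(C)c3O)c(C)c2OC)cc(C)c1C(=O)O | target

**Step count and risks**

Total step count: 20.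
Longest linear sequence: 13 steps (steps 1, 2, 10, 11, 12, 13, 14, 15, 16, 17, 18, 19, 20).

Three steps most likely to fail:

Step 2 (one-pot chlorination/dehydrochlorination). It may give mixtures of 6 with ring-halogenated material or stall at the chloro-dione. The fallback sets out from 4 and comes back at 6. Treat 4 with Br2 (2.1 equiv) in AcOH at rt. The first equivalent gives methyl 3-bromo-3,6-dimethyl-2,4-dioxocyclohexane-1-carboxylate F1, which loses HBr and aromatises. The second equivalent deliberately brominates the only free ring position to give a single crystalline compound, methyl 3-bromo-4,6-dihydroxy-2,5-dimethylbenzoate F2. Hydrogenolysis of the aryl bromide (H2, Pd/C, NaOAc, MeOH, rt) then delivers 6.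

Step 10 (formylation at the crowded C5, flanked by OH and CH3, followed by the reduction of step 11). The fallback sets out from 1 and comes back at 17, building the extra methyl into the ring construction instead of adding it to the arene. Michael addition of 1 to (E)-4-methylhex-4-en-3-one F3 (NaOMe, MeOH, reflux) gives dimethyl 2-(3-methyl-4-oxohexan-2-yl)propanedioate F4. This closes in the same pot by Claisen condensation to methyl 3,5,6-trimethyl-2,4-dioxocyclohexane-1-carboxylate F5. NCS in DMF as in step 2 gives methyl 3-chloro-3,5,6-trimethyl-2,4-dioxocyclohexane-1-carboxylate F6, which loses HCl on warming to give 17.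

Step 17 (esterification of a 2,6-disubstituted acid with a 2,6-dimethylphenol under acidic TFAA conditions; risk of low conversion or benzyl ether loss). The fallback sets out from 8 and comes back at 24, replacing acid-mediated mixed-anhydride activation by base-mediated acylation of a phenoxide. Convert 8 with oxalyl chloride and cat. DMF in CH2Cl2 into isolated 2,4-bis(benzyloxy)-3,6-dimethylbenzoyl chloride F7. Deprotonate 22 with NaH in THF at 0 °C and acylate the sodium phenoxide with F7 (0 °C → rt) to give 24.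

**Further compounds**
F1 | step 2 | methyl 3-bromo-3,6-dimethyl-2,4-dioxocyclohexane-1-carboxylate | COC(=O)C1C(C)CC(=O)C(C)(Br)C1=O
F2 | step 2 | methyl 3-bromo-4,6-dihydroxy-2,5-dimethylbenzoate | COC(=O)c1c(C)c(Br)c(O)c(C)c1O
F3 | step 10 | (E)-4-methylhex-4-en-3-one | C/C=C(\C)C(=O)CC
F4 | step 10 | dimethyl 2-(3-methyl-4-oxohexan-2-yl)propanedioate | CCC(=O)C(C)C(C)C(C(=O)OC)C(=O)OC
F5 | step 10 | methyl 3,5,6-trimethyl-2,4-dioxocyclohexane-1-carboxylate | COC(=O)C1C(C)C(C)C(=O)C(C)C1=O
F6 | step 10 | methyl 3-chloro-3,5,6-trimethyl-2,4-dioxocyclohexane-1-carboxylate | COC(=O)C1C(C)C(C)C(=O)C(C)(Cl)C1=O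
F7 | step 17 | 2,4-bis(benzyloxy)-3,6-dimethylbenzoyl chloride | O=C(Cl)c1c(C)cc(OCc2ccccc2)c(C)c1OCc1ccccc1
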